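## Retrosynthetic overview

1. Feature: the (E)-C2'=C3' alkene of the side chain (ArCH2 = C1') has CH3 on C3' and the benzylic carbon C1' on C2', cis to each other, so it is the syn adduct of CH3 and ArCH2 across a terminal C2'≡C3' alkyne. The only ring, the arene, is bought; no ring is formed.
2. Key disconnection: C3'–CH3 and C1'–C2' in one pot, giving alkyne 23 (C2'–C15', C5' OTBS, C12' OTES), Me3Al and benzylic chloride 6.
3. Alkyne 23 comes from enal 21 by catalyst-controlled propargylboration (sets C5'). Enal 21 comes from alkyne 17 by methylalumination/hydroxymethylation (sets C6'=C7'). Alkyne 17 comes from Evans methylation of a hept-6-ynoyl imide (sets C11'), then a terminal epoxide opened by an isobutenyl cuprate (C12'–C15').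
4. Chloride 6 comes from 4-methoxy-2-methylphenol by ortho-formylation, O-methylation, reduction and chlorination.
5. After the key step: TES removal, C12' oxidation, TBS removal, oxidative demethylation to the quinone, reduction to the hydroquinone.

Key step: step 16

Assumption 1: C12' is carried as a mixture of epimers from step 9 to step 17, because step 18 converts it into the ketone.
Assumption 2: (R)-TRIP is taken to direct the propargyl group to the Re face of the aldehyde, as in its allyl- and propargylborations of aryl and conjugated aldehydes; if the opposite sense is found, the (S)-acid is used.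

## Route

Step 1
Reactants: 1 4-methoxy-2-methylphenol
Product: 3 2-hydroxy-5-methoxy-3-methylbenzaldehyde, via hydroxymethylphenol 2 (not isolated)
Conditions: (CH2O)n, MgCl2, Et3N, MeCN, reflux
Reagents that add atoms: paraformaldehyde (formaldehyde), C=O
Why: Casnati–Skattebøl ortho-formylation; the magnesium phenoxide delivers formaldehyde to the only free ortho position and a second formaldehyde oxidises the benzylic alkoxide by hydride transfer.

Step 2
Reactants: 3 2-hydroxy-5-methoxy-3-methylbenzaldehyde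
Product: 4 2,5-dimethoxy-3-methylbenzaldehyde
Conditions: MeI, K2CO3, DMF, rt
Reagents that add atoms: iodomethane, CI
Why: Williamson O-methylation of the phenoxide, which is the only acidic site.

Step 3
Reactants: 4 2,5-dimethoxy-3-methylbenzaldehyde
Product: 5 (2,5-dimethoxy-3-methylphenyl)methanol
Conditions: NaBH4, MeOH, 0 °C
Reagents that add atoms: none
Why: Borohydride reduction of an aryl aldehyde to the benzylic alcohol.

Step 4
Reactants: 5 (2,5-dimethoxy-3-methylphenyl)methanol
Product: 6 1-(chloromethyl)-2,5-dimethoxy-3-methylbenzene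
Conditions: SOCl2, CH2Cl2, 0 °C to rt; used freshly prepared
Reagents that add atoms: thionyl chloride, O=S(Cl)Cl
Why: Chlorodehydroxylation through the chlorosulfite, fast for an electron-rich benzylic alcohol.

Step 5
Reactants: 7 hept-6-ynoic acid; 8 (S)-4-benzyl-1,3-oxazolidin-2-one
Product: 10 (4S)-4-benzyl-3-(hept-6-ynoyl)-1,3-oxazolidin-2-one, via mixed pivalic anhydride 9 (not isolated)
Conditions: PivCl, Et3N, THF, −20 °C; then LiCl, 8, −20 °C to rt
Reagents that add atoms: none
Why: N-acylation of the oxazolidinone by the mixed anhydride under LiCl/Et3N activation, mild enough to leave the terminal alkyne untouched.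

Step 6
Reactants: 10 (4S)-4-benzyl-3-(hept-6-ynoyl)-1,3-oxazolidin-2-one
Product: 12 (4S)-4-benzyl-3-[(2S)-2-methylhept-6-ynoyl]-1,3-oxazolidin-2-one, via sodium enolate 11 (not isolated)
Conditions: NaN(SiMe3)2 (1.1 equiv), THF, −78 °C; MeI, −78 to −40 °C
Reagents that add atoms: iodomethane, CI
Why: Evans alkylation; the chelated (Z)-enolate is methylated on the face opposite the benzyl group, which sets C11' as (S), and the imide α-CH is far more acidic than the alkyne C–H.

Step 7
Reactants: 12 (4S)-4-benzyl-3-[(2S)-2-methylhept-6-ynoyl]-1,3-oxazolidin-2-one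
Product: 13 (S)-2-methylhept-6-yn-1-ol
Conditions: LiBH4, MeOH (1 equiv), THF, 0 °C
Reagents that add atoms: none
Why: Reductive cleavage of the N-acyl oxazolidinone at the exocyclic carbonyl, without touching the α-stereocentre, and the auxiliary is recovered.

Step 8
Reactants: 13 (S)-2-methylhept-6-yn-1-ol
Product: 14 (S)-2-methylhept-6-ynal
Conditions: Dess–Martin periodinane, NaHCO3, CH2Cl2, 0 °C to rt; crude aldehyde used at once
Reagents that add atoms: none
Why: Dess–Martin oxidation is non-basic, so the α-methyl aldehyde should not epimerise.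

Step 9
Reactants: 14 (S)-2-methylhept-6-ynal
Product: 15 2-[(2S)-hept-6-yn-2-yl]oxirane (both epimers at the oxirane carbon)
Conditions: Me3S+ I−, n-BuLi, THF, −10 °C; then 14, −10 °C to rt
Reagents that add atoms: trimethylsulfonium iodide, C[S+](C)C.[I-]
Why: Corey–Chaykovsky epoxidation; the sulfonium ylide is too weak a base to deprotonate the alkyne and adds to the aldehyde faster than it enolises it at low temperature.

Step 10
Reactants: 15 2-[(2S)-hept-6-yn-2-yl]oxirane
Product: 16 (6S)-2,6-dimethylundec-2-en-10-yn-5-ol (C5 epimers)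
Conditions: 2-methylprop-1-enylmagnesium bromide (3 equiv), CuBr·SMe2 (20 mol%), THF, −30 to 0 °C
Reagents that add atoms: 2-methylprop-1-enylmagnesium bromide, CC(C)=C[Mg]Br
Why: Copper-catalysed Grignard opening of a terminal epoxide at its CH2 carbon gives the linear homoprenyl carbinol, which a prenyl metal would not give because it adds through its tertiary carbon.

Step 11
Reactants: 16 (6S)-2,6-dimethylundec-2-en-10-yn-5-ol
Product: 17 triethyl{[(6S)-2,6-dimethylundec-2-en-10-yn-5-yl]oxy}silane
Conditions: TESCl, imidazole, DMAP (cat.), CH2Cl2, 0 °C to rt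
Reagents that add atoms: chlorotriethylsilane, CC[Si](Cl)(CC)CC
Why: Standard silylation of a secondary alcohol; the TES ether masks C12' against Me3Al and can later be removed in the presence of TBS.

Step 12
Reactants: 17 triethyl{[(6S)-2,6-dimethylundec-2-en-10-yn-5-yl]oxy}silane
Product: 20 (2E,7S)-3,7,11-trimethyl-8-(triethylsilyloxy)dodeca-2,10-dien-1-ol, via alkenyldimethylalane 18 (not isolated), via lithium alkenylalanate 19 (not isolated)
Conditions: Me3Al (3 equiv), Cp2ZrCl2 (0.5 equiv), CH2Cl2, 0 °C to rt; volatiles removed; THF, n-BuLi, −78 °C; (CH2O)n, −78 °C to rt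
Reagents that add atoms: trimethylaluminium, C[Al](C)C; paraformaldehyde (formaldehyde), C=O
Why: Zirconium-catalysed syn-methylalumination of the terminal alkyne (Negishi carboalumination) places CH3 on C7' and Al on C6', and the derived alanate adds to formaldehyde with retention to give the (E)-allylic alcohol.

Step 13
Reactants: 20 (2E,7S)-3,7,11-trimethyl-8-(triethylsilyloxy)dodeca-2,10-dien-1-ol
Product: 21 (2E,7S)-3,7,11-trimethyl-8-(triethylsilyloxy)dodeca-2,10-dienal
Conditions: MnO2 (activated, excess), CH2Cl2, rt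
Reagents that add atoms: none
Why: MnO2 oxidises allylic alcohols selectively and should not isomerise the (E)-alkene.

Step 14
Reactants: 21 (2E,7S)-3,7,11-trimethyl-8-(triethylsilyloxy)dodeca-2,10-dienal
Product: 22 (4R,5E,10S)-6,10,14-trimethyl-11-(triethylsilyloxy)pentadeca-5,13-dien-1-yn-4-ol
Conditions: allenylboronic acid pinacol ester (1.5 equiv), (R)-TRIP [(R)-3,3'-bis(2,4,6-triisopropylphenyl)-1,1'-binaphthyl-2,2'-diyl hydrogen phosphate, 10 mol%], 4 Å molecular sieves, toluene, −20 °C
Reagents that add atoms: allenylboronic acid pinacol ester, C=C=CB1OC(C)(C)C(C)(C)O1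
Why: Chiral phosphoric acid-catalysed propargylboration through a six-membered chair transition state gives the homopropargylic 1,2-adduct only, and the catalyst directs attack to the Re face of the enal, which sets C5' as (R) independently of the remote C11' and C12' centres.

Step 15
Reactants: 22 (4R,5E,10S)-6,10,14-trimethyl-11-(triethylsilyloxy)pentadeca-5,13-dien-1-yn-4-ol
Product: 23 tert-butyl{[(4R,5E,10S)-6,10,14-trimethyl-11-(triethylsilyloxy)pentadeca-5,13-dien-1-yn-4-yl]oxy}dimethylsilane
Conditions: TBSCl, imidazole, DMF, rt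
Reagents that add atoms: tert-butylchlorodimethylsilane, CC(C)(C)[Si](C)(C)Cl
Why: Silylation of the secondary allylic alcohol under non-acidic conditions that leave the TES ether in place.

Step 16
Reactants: 23 tert-butyl{[(4R,5E,10S)-6,10,14-trimethyl-11-(triethylsilyloxy)pentadeca-5,13-dien-1-yn-4-yl]oxy}dimethylsilane; 6 1-(chloromethyl)-2,5-dimethoxy-3-methylbenzene
Product: 25 1-[(2E,5R,6E,11S)-5-(tert-butyldimethylsilyloxy)-3,7,11,15-tetramethyl-12-(triethylsilyloxy)hexadeca-2,6,14-trien-1-yl]-2,5-dimethoxy-3-methylbenzene, via alkenyldimethylalane 24 (not isolated)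
Conditions: Me3Al (2.5 equiv), Cp2ZrCl2 (0.3 equiv), CH2Cl2, 0 °C to rt; volatiles and excess Me3Al removed in vacuo; then 6 (1.1 equiv), Pd(PPh3)4 (5 mol%), THF, rt
Reagents that add atoms: trimethylaluminium, C[Al](C)C
Why: Cp2ZrCl2 and Me3Al form a cationic methylzirconocene–aluminate that adds CH3–metal syn across the terminal C2'≡C3' bond with methyl on the internal C3', and Zr-to-Al exchange leaves the (E)-alkenyldimethylalane 24. Zerovalent palladium then inserts into the benzylic C–Cl bond of 6, the alkenyl group passes from aluminium to palladium with retention, and reductive elimination forms C1'–C2'. The closest known reaction type is the zirconium-catalysed methylalumination of terminal alkynes followed by Pd- or Ni-catalysed coupling of the alkenylalane with a benzylic chloride, established for prenylated arene and quinone side chains. No ring closes and no stereocentre is made; the only new stereo-element is the (E)-C2'=C3' geometry, fixed by syn addition and retentive coupling, so that C1' ends trans to C4'. The step needs methyl at the internal carbon, reaction at the single terminal alkyne only, and alkenyl rather than methyl transfer: the two trisubstituted alkenes and the silyl ethers at C5' and C12' are inert to Me3Al/Cp2ZrCl2 at room temperature, and stripping excess Me3Al before palladium is added limits methylation of 6.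

Step 17
Reactants: 25 1-[(2E,5R,6E,11S)-5-(tert-butyldimethylsilyloxy)-3,7,11,15-tetramethyl-12-(triethylsilyloxy)hexadeca-2,6,14-trien-1-yl]-2,5-dimethoxy-3-methylbenzene
Product: 26 (2E,5R,6E,11S)-5-(tert-butyldimethylsilyloxy)-1-(2,5-dimethoxy-3-methylphenyl)-3,7,11,15-tetramethylhexadeca-2,6,14-trien-12-ol (C12' epimers)
Conditions: PPTS (0.2 equiv), MeOH/CH2Cl2 1:1, 0 °C
Reagents that add atoms: none
Why: Mild acid methanolysis cleaves a secondary TES ether much faster than a secondary TBS ether.

Step 18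
Reactants: 26 (2E,5R,6E,11S)-5-(tert-butyldimethylsilyloxy)-1-(2,5-dimethoxy-3-methylphenyl)-3,7,11,15-tetramethylhexadeca-2,6,14-trien-12-ol
Product: 27 (2E,5R,6E,11S)-5-(tert-butyldimethylsilyloxy)-1-(2,5-dimethoxy-3-methylphenyl)-3,7,11,15-tetramethylhexadeca-2,6,14-trien-12-one
Conditions: Dess–Martin periodinane, NaHCO3, CH2Cl2, 0 °C to rt
Reagents that add atoms: none
Why: Buffered Dess–Martin oxidation converts both C12' epimers into the ketone without epimerising C11' or conjugating the C14'=C15' alkene.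

Step 19
Reactants: 27 (2E,5R,6E,11S)-5-(tert-butyldimethylsilyloxy)-1-(2,5-dimethoxy-3-methylphenyl)-3,7,11,15-tetramethylhexadeca-2,6,14-trien-12-one
Product: 28 (2E,5R,6E,11S)-1-(2,5-dimethoxy-3-methylphenyl)-5-hydroxy-3,7,11,15-tetramethylhexadeca-2,6,14-trien-12-one
Conditions: HF·pyridine, pyridine, THF, 0 °C to rt
Reagents that add atoms: none
Why: Buffered fluoride desilylation is neither basic enough to isomerise the β,γ-unsaturated ketone nor acidic enough to ionise the allylic alcohol.

Step 20
Reactants: 28 (2E,5R,6E,11S)-1-(2,5-dimethoxy-3-methylphenyl)-5-hydroxy-3,7,11,15-tetramethylhexadeca-2,6,14-trien-12-one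
Product: 29 2-[(2E,5R,6E,11S)-5-hydroxy-3,7,11,15-tetramethyl-12-oxohexadeca-2,6,14-trien-1-yl]-6-methylcyclohexa-2,5-diene-1,4-dione
Conditions: (NH4)2Ce(NO3)6 (2.5 equiv), MeCN/H2O 2:1, 0 °C, short reaction time
Reagents that add atoms: water, O
Why: Oxidative demethylation of the 1,4-dimethoxyarene by tetravalent cerium goes through the arene radical cation and ipso attack of water, and is much faster than oxidation of isolated alkenes or of the secondary alcohol.

Step 21
Reactants: 29 2-[(2E,5R,6E,11S)-5-hydroxy-3,7,11,15-tetramethyl-12-oxohexadeca-2,6,14-trien-1-yl]-6-methylcyclohexa-2,5-diene-1,4-dione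
Product: 30 2-[(2E,5R,6E,11S)-5-hydroxy-3,7,11,15-tetramethyl-12-oxohexadeca-2,6,14-trien-1-yl]-6-methylbenzene-1,4-diol (target)
Conditions: Na2S2O4, EtOAc/H2O, rt, under argon
Reagents that add atoms: none
Why: Dithionite reduces the benzoquinone to the hydroquinone without touching the ketone, the alkenes or the alcohol; the air-sensitive product is isolated under inert gas.

## Compound list

1 | 4-methoxy-2-methylphenol | COc1ccc(O)c(C)c1 | starting material
2 | 2-(hydroxymethyl)-4-methoxy-6-methylphenol (magnesium salt in the flask) | COc1cc(C)c(O)c(CO)c1 | intermediate (not isolated)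
3 | 2-hydroxy-5-methoxy-3-methylbenzaldehyde | COc1cc(C)c(O)c(C=O)c1 | intermediate
4 | 2,5-dimethoxy-3-methylbenzaldehyde | COc1cc(C)c(OC)c(C=O)c1 | intermediate
5 | (2,5-dimethoxy-3-methylphenyl)methanol | COc1cc(C)c(OC)c(CO)c1 | intermediate
6 | 1-(chloromethyl)-2,5-dimethoxy-3-methylbenzene | COc1cc(C)c(OC)c(CCl)c1 | intermediate
7 | hept-6-ynoic acid | C#CCCCCC(=O)O | starting material
8 | (S)-4-benzyl-1,3-oxazolidin-2-one | O=C1OC[C@H](Cc2ccccc2)N1 | starting material
9 | hept-6-ynoic pivalic anhydride | C#CCCCCC(=O)OC(=O)C(C)(C)C | intermediate (not isolated)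
10 | (4S)-4-benzyl-3-(hept-6-ynoyl)-1,3-oxazolidin-2-one | C#CCCCCC(=O)N1[C@@H](Cc2ccccc2)COC1=O | intermediate
11 | sodium (Z)-enolate of 10 | C#CCCC/C=C(\[O-])N1[C@@H](Cc2ccccc2)COC1=O.[Na+] | intermediate (not isolated)
12 | (4S)-4-benzyl-3-[(2S)-2-methylhept-6-ynoyl]-1,3-oxazolidin-2-one | C#CCCC[C@H](C)C(=O)N1[C@@H](Cc2ccccc2)COC1=O | intermediate
13 | (S)-2-methylhept-6-yn-1-ol | C#CCCC[C@H](C)CO | intermediate
14 | (S)-2-methylhept-6-ynal | C#CCCC[C@H](C)C=O | intermediate
15 | 2-[(2S)-hept-6-yn-2-yl]oxirane (epimers at the oxirane carbon) | C#CCCC[C@H](C)C1CO1 | intermediate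
16 | (6S)-2,6-dimethylundec-2-en-10-yn-5-ol (C5 epimers) | C#CCCC[C@H](C)C(O)CC=C(C)C | intermediate
17 | triethyl{[(6S)-2,6-dimethylundec-2-en-10-yn-5-yl]oxy}silane | C#CCCC[C@H](C)C(O[Si](CC)(CC)CC)CC=C(C)C | intermediate
18 | dimethyl[(1E,6S)-2,6,10-trimethyl-7-(triethylsilyloxy)undeca-1,9-dien-1-yl]alane | C[Al](C)/C=C(C)/CCC[C@H](C)C(O[Si](CC)(CC)CC)CC=C(C)C | intermediate (not isolated)
19 | lithium butyl(dimethyl)[(1E,6S)-2,6,10-trimethyl-7-(triethylsilyloxy)undeca-1,9-dien-1-yl]alanate | [Li+].CCCC[Al-](C)(C)/C=C(C)/CCC[C@H](C)C(O[Si](CC)(CC)CC)CC=C(C)C | intermediate (not isolated)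
20 | (2E,7S)-3,7,11-trimethyl-8-(triethylsilyloxy)dodeca-2,10-dien-1-ol | OC/C=C(C)/CCC[C@H](C)C(O[Si](CC)(CC)CC)CC=C(C)C | intermediate
21 | (2E,7S)-3,7,11-trimethyl-8-(triethylsilyloxy)dodeca-2,10-dienal | O=C/C=C(C)/CCC[C@H](C)C(O[Si](CC)(CC)CC)CC=C(C)C | intermediate
22 | (4R,5E,10S)-6,10,14-trimethyl-11-(triethylsilyloxy)pentadeca-5,13-dien-1-yn-4-ol | C#CC[C@@H](O)/C=C(C)/CCC[C@H](C)C(O[Si](CC)(CC)CC)CC=C(C)C | intermediate
23 | tert-butyl{[(4R,5E,10S)-6,10,14-trimethyl-11-(triethylsilyloxy)pentadeca-5,13-dien-1-yn-4-yl]oxy}dimethylsilane (C2'–C15' alkyne) | C#CC[C@@H](O[Si](C)(C)C(C)(C)C)/C=C(C)/CCC[C@H](C)C(O[Si](CC)(CC)CC)CC=C(C)C | intermediate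
24 | dimethyl[(1E,4R,5E,10S)-4-(tert-butyldimethylsilyloxy)-2,6,10,14-tetramethyl-11-(triethylsilyloxy)pentadeca-1,5,13-trien-1-yl]alane | C[Al](C)/C=C(C)/C[C@@H](O[Si](C)(C)C(C)(C)C)/C=C(C)/CCC[C@H](C)C(O[Si](CC)(CC)CC)CC=C(C)C | intermediate (not isolated)
25 | 1-[(2E,5R,6E,11S)-5-(tert-butyldimethylsilyloxy)-3,7,11,15-tetramethyl-12-(triethylsilyloxy)hexadeca-2,6,14-trien-1-yl]-2,5-dimethoxy-3-methylbenzene | COc1cc(C)c(OC)c(C/C=C(C)/C[C@@H](O[Si](C)(C)C(C)(C)C)/C=C(C)/CCC[C@H](C)C(O[Si](CC)(CC)CC)CC=C(C)C)c1 | intermediate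
26 | (2E,5R,6E,11S)-5-(tert-butyldimethylsilyloxy)-1-(2,5-dimethoxy-3-methylphenyl)-3,7,11,15-tetramethylhexadeca-2,6,14-trien-12-ol (C12' epimers) | COc1cc(C)c(OC)c(C/C=C(C)/C[C@@H](O[Si](C)(C)C(C)(C)C)/C=C(C)/CCC[C@H](C)C(O)CC=C(C)C)c1 | intermediate
27 | (2E,5R,6E,11S)-5-(tert-butyldimethylsilyloxy)-1-(2,5-dimethoxy-3-methylphenyl)-3,7,11,15-tetramethylhexadeca-2,6,14-trien-12-one | COc1cc(C)c(OC)c(C/C=C(C)/C[C@@H](O[Si](C)(C)C(C)(C)C)/C=C(C)/CCC[C@H](C)C(=O)CC=C(C)C)c1 | intermediate
28 | (2E,5R,6E,11S)-1-(2,5-dimethoxy-3-methylphenyl)-5-hydroxy-3,7,11,15-tetramethylhexadeca-2,6,14-trien-12-one | COc1cc(C)c(OC)c(C/C=C(C)/C[C@@H](O)/C=C(C)/CCC[C@H](C)C(=O)CC=C(C)C)c1 | intermediate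
29 | 2-[(2E,5R,6E,11S)-5-hydroxy-3,7,11,15-tetramethyl-12-oxohexadeca-2,6,14-trien-1-yl]-6-methylcyclohexa-2,5-diene-1,4-dione | CC1=CC(=O)C=C(C/C=C(C)/C[C@@H](O)/C=C(C)/CCC[C@H](C)C(=O)CC=C(C)C)C1=O | intermediate
30 | 2-[(2E,5R,6E,11S)-5-hydroxy-3,7,11,15-tetramethyl-12-oxohexadeca-2,6,14-trien-1-yl]-6-methylbenzene-1,4-diol | CC(C)=CCC(=O)[C@@H](C)CCC/C(C)=C/[C@H](O)C/C(C)=C/Cc1cc(O)cc(C)c1O | target

## Step count and risks

Total step count: 21 (steps 1–4 for the arene fragment, steps 5–15 for the alkyne, steps 16–21 for assembly and end game).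
Longest linear sequence: 17 steps (steps 5–21, from hept-6-ynoic acid 7 to target 30).

Steps most likely to fail:

Step 16 (key step). The alkenylalane may protodealuminate before it couples, methyl may transfer to the benzylpalladium intermediate instead of alkenyl, or Me3Al may ionise the allylic silyl ether. Fallback: setting out from 23, the same methylalumination is run and alane 24 is quenched with I2 to give the (E)-alkenyl iodide F1. Separately, chloride 6 is inserted with zinc dust and LiCl in THF to give benzylzinc chloride F2. Pd(PPh3)4-catalysed Negishi coupling of F1 with F2 then forms the C1'–C2' bond with the polarity of the partners reversed, and the route is rejoined at 25.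

Step 14. The β,β-disubstituted enal may react slowly and with insufficient facial selectivity, giving a C5' epimer mixture that cannot be separated. Fallback: setting out from 21, zinc-mediated Barbier addition of propargyl bromide (Zn, THF/aq. NH4Cl) gives carbinol F3 as a mixture of C5' epimers. Sharpless kinetic resolution (Ti(OiPr)4, L-(+)-diisopropyl tartrate, t-BuOOH 0.6 equiv, 4 Å molecular sieves, CH2Cl2, −20 °C) epoxidises the (5'S)-epimer to epoxy alcohol F4 and leaves the (5'R)-carbinol untouched; chromatographic separation returns the route to 22.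

Step 20. The acidic cerium oxidant may ionise or over-oxidise the free allylic alcohol at C5' during oxidative demethylation. Fallback: setting out from 27, the oxidation with (NH4)2Ce(NO3)6 is run while C5' still carries its silyl ether, giving silyloxy quinone F5. HF·pyridine then removes the silyl group and the route is rejoined at 29.

Further compounds

F1 | step 16 | tert-butyl{[(1E,4R,5E,10S)-1-iodo-2,6,10,14-tetramethyl-11-(triethylsilyloxy)pentadeca-1,5,13-trien-4-yl]oxy}dimethylsilane | I/C=C(C)/C[C@@H](O[Si](C)(C)C(C)(C)C)/C=C(C)/CCC[C@H](C)C(O[Si](CC)(CC)CC)CC=C(C)C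
F2 | step 16 | (2,5-dimethoxy-3-methylbenzyl)zinc chloride | COc1cc(C)c(OC)c(C[Zn]Cl)c1
F3 | step 14 | (5E,10S)-6,10,14-trimethyl-11-(triethylsilyloxy)pentadeca-5,13-dien-1-yn-4-ol (C4 epimers) | C#CCC(O)/C=C(C)/CCC[C@H](C)C(O[Si](CC)(CC)CC)CC=C(C)C
F4 | step 14 | (1S)-1-{(2S,3S)-3-[(4S)-4,8-dimethyl-5-(triethylsilyloxy)non-7-en-1-yl]-3-methyloxiran-2-yl}but-3-yn-1-ol | C#CC[C@H](O)[C@@H]1O[C@@]1(C)CCC[C@H](C)C(O[Si](CC)(CC)CC)CC=C(C)C
F5 | step 20 | 2-[(2E,5R,6E,11S)-5-(tert-butyldimethylsilyloxy)-3,7,11,15-tetramethyl-12-oxohexadeca-2,6,14-trien-1-yl]-6-methylcyclohexa-2,5-diene-1,4-dione | CC1=CC(=O)C=C(C/C=C(C)/C[C@@H](O[Si](C)(C)C(C)(C)C)/C=C(C)/CCC[C@H](C)C(=O)CC=C(C)C)C1=O
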